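It is easy to count 25 h as the reaction time of this fed flask, but monomer fed at 15 h has had 10.0 h of it, and the rising volume thins whatever reacts.

| flask | free monomer | pre-initiator | impurity | remark | time |
|---|---|---|---|---|---|
| winter | 0.10 M (fed, over 15 h) | 4.2 mM | 0.75 mM | run made earlier; the fed solution adds 1.0 times the starting volume |  |
| flask | 0.20 M (fed, over 15 h) | 4.2 mM | 0.75 mM | the fed solution adds 1.0 times the starting volume | 25 h |

winter run (percent of the free monomer charged)

| time / h | monomer in chains / % | free monomer / % |
|---|---|---|
| 1.00 | 0 | 7 |
| 2.50 | 1 | 18 |
| 5.00 | 5 | 30 |
| 8.00 | 8 | 47 |

(scatter of a reading: 1.5 percentage points)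

* average number of monomer units in a chain (chains begun, living or dead) at 25 h
* part of the free monomer that has reacted at 25 h

- every charge counts on the volume at the start, and the solution that is fed holds the whole dose
- the average divides the monomer in chains by the number of chains begun, living and dead together
- the earlier runs do not show the number of chains; that part of a forecast is a guess
- percentages count the whole charge, also what has not yet gone in

I assumed a fixed number of chains and a rate first order in free monomer (pseudo-first-order). Each hour then counts divided by the current volume over the starting volume, and I call the sum of such hours the exposure.

Two extreme flasks can be solved in the head. With the whole charge in at the start, the exposure is 15.4 h. With the whole charge arriving at the end of the feed, it is 5.00 h. Every portion enters between those two moments, so on these assumptions the real flask lies between them. I let the portion fed at 7.50 h stand for the whole, with exposure 9.32 h.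

In the winter run, I took the readings at 5.00 h and 8.00 h, with mid-portion exposures 2.00 h and 2.87 h. Pooling their logarithms of chains plus free monomer over free monomer, I read the decade exposure, the exposure that cuts free monomer by a factor of ten, as 36.0 h.

The flask has the same pre-initiator and impurity as the winter run, so I carried this reading over. Its 0.259 decades gave my estimate of 44.9% reacted, between the extremes 27.4% and 62.7%. Guessing that each impurity removes one chain left 3.45 mM of chains, so I reckoned dp at 26.0.

The forecast put dp at 22 (15 to 38) and the reacted part at 39% (29% to 50%), both lower than mine, and it said: “Growth is slow, with little sign of monomer loss elsewhere”.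

The flask gave dp 26.1 and 45.0% reacted.

    initiator + impurity → spent initiator (k = 4290 L mol⁻¹ h⁻¹)
    pre-initiator → initiator (k = 1.90 h⁻¹)
    free monomer + initiator → living end + monomer in chains (k = 10.2 L mol⁻¹ h⁻¹)
    free monomer + living end → monomer in chains + living end, rate k4*[living end]*[free monomer] (k = 19.0 L mol⁻¹ h⁻¹)

The neighbour flask held 0.0011 M of pre-initiator, with the impurity as before, so the same guess left 0.350 mM of chains. With the rate in proportion to chains, its decade exposure stretched to 355 h. From the exposure of 9.32 h I then reckoned 5.86% reacted and dp 33.5. That neighbour flask gave 6.14% reacted and dp 34.5. Its living end stood at 1.78 × 10⁻⁴ M at 25.0 h, which on the starting volume is 0.355 mM.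

(All runs are simulated for substances that don't exist; the scatter is artificial.)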